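**Strategy**

The two end groups come from one C15 phosphonium salt, joined to a C10 dialdehyde by two Wittig reactions; the sulfate is put on the C25 aldehyde in between. Everything rests on a formal [3+3] annulation that builds the six-membered ring (C1 gem-dimethyl carbon, C2 and C3 carbinol carbons, C4 methylene, C5, C6 chain-bearing carbon) in one operation: the bis-silyl dienol ether of methyl acetoacetate (C4–C5–C6) adds to the aldehyde carbon C3 and then to the tertiary epoxide carbon C1 of an enantioenriched epoxy aldehyde made by Sharpless epoxidation. It exploits the 1,3-relationship of oxygenated C3 and quaternary C1 across the C2 stereocentre. The precursors are an oxirane carbaldehyde and an open-chain diene.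

Key step: step 3

Remark: the target is drawn as the free hydrogen sulfate, so the sulfate monoester is carried as its sodium salt and protonated only in the last operation; ring atoms are numbered as in carotenoids (C1 = CMe2, C2 and C3 = carbinol carbons, C4 = CH2, C5 = methyl-bearing sp2 carbon, C6 = chain-bearing sp2 carbon).

**Route**

Step 1
Reactants: 1 3-methylbut-2-en-1-ol (prenol)
Product: 2 [(2S)-3,3-dimethyloxiran-2-yl]methanol
Conditions: Ti(OiPr)4 (5 mol %), L-(+)-diethyl tartrate (6 mol %), t-BuOOH, 4 Å molecular sieves, CH2Cl2, −20 °C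
Reagents that add atoms: tert-butyl hydroperoxide, CC(C)(C)OO
Why: Sharpless asymmetric epoxidation of a primary allylic alcohol, in which the L-(+)-tartrate catalyst delivers oxygen to the alkene face that gives the (2S) epoxy alcohol and so fixes the later C2 carbinol.

Step 2
Reactants: 2 [(2S)-3,3-dimethyloxiran-2-yl]methanol
Product: 3 (2R)-3,3-dimethyloxirane-2-carbaldehyde
Conditions: Dess–Martin periodinane, pyridine, CH2Cl2, 0 °C to rt; used at once as a CH2Cl2 solution
Reagents that add atoms: none
Why: Dess–Martin oxidation under buffered, non-aqueous conditions should give the volatile epoxy aldehyde without opening the epoxide or touching its stereocentre (the descriptor changes from S to R only through the priority rules).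

Step 3
Reactants: 3 (2R)-3,3-dimethyloxirane-2-carbaldehyde; 4 1-methoxy-1,3-bis(trimethylsilyloxy)buta-1,3-diene
Product: 6 methyl (4S,5R)-4,5-dihydroxy-6,6-dimethyl-2-oxocyclohexane-1-carboxylate, via bis-silylated epoxy aldol adduct 5 (not isolated)
Conditions: BF3·OEt2 (1.1 equiv), CH2Cl2, −78 °C, then −78 to −10 °C; aq. NaHCO3; citric acid, MeOH, rt
Reagents that add atoms: none
Why: Proposed new method: BF3 should first trigger a vinylogous Mukaiyama aldol addition of the terminal carbon of 4 to the aldehyde of 3 (bond C3–C4), and on warming the enol silane left in 5 should attack the BF3-activated epoxide at its tertiary carbon (bond C1–C6), the way the first alkene does in an epoxide-initiated cation–olefin cyclization. The closest known reaction types are the vinylogous Mukaiyama aldol reaction of 1,3-bis(silyloxy)dienes, their Lewis-acid [3+3] cyclizations with 1,3-dielectrophiles, and epoxy-polyene cyclizations terminated by enol silanes; the union of aldol addition and epoxide opening in one flask is the untested part. The ring closes by a 6-endo-tet opening of the epoxide (6-enolendo on the nucleophile side) through a chair in which the developing tertiary cation at C1 is stabilised by its two methyl groups, which is what overrides 5-exo attack at C2. C2 keeps the configuration set in step 1 because its C–O bond is not broken, C3 is set by Felkin–Anh addition anti to the epoxide C–O bond (reinforced by the cis methyl group) and should therefore come out cis to the C2 oxygen, and the new stereocentre between ketone and ester is epimerisable and later becomes sp2. The step needs terminal (gamma) attack of the diene, carbon instead of oxygen alkylation in the ring closure, and tertiary instead of secondary opening of the epoxide; these are secured by the reactivity of the terminal carbon of the dienol ether, by the silyl group that stays on the enol oxygen, and by the gem-dimethyl substitution.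

Step 4
Reactants: 6 methyl (4S,5R)-4,5-dihydroxy-6,6-dimethyl-2-oxocyclohexane-1-carboxylate
Product: 7 methyl (4S,5R)-4,5-dihydroxy-6,6-dimethyl-2-{[(trifluoromethyl)sulfonyl]oxy}cyclohex-1-ene-1-carboxylate
Conditions: NaH (1.05 equiv), THF, 0 °C; PhNTf2, 0 °C to rt
Reagents that add atoms: N-phenylbis(trifluoromethanesulfonimide), FC(F)(F)S(=O)(=O)N(c1ccccc1)S(=O)(=O)C(F)(F)F
Why: Enol triflate formation, in which one equivalent of NaH deprotonates only the beta-keto ester and the mild triflimide sulfonylates the enolate oxygen while the two alcohols and both stereocentres stay untouched.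

Step 5
Reactants: 7 methyl (4S,5R)-4,5-dihydroxy-6,6-dimethyl-2-{[(trifluoromethyl)sulfonyl]oxy}cyclohex-1-ene-1-carboxylate
Product: 8 methyl (4S,5R)-4,5-dihydroxy-2,6,6-trimethylcyclohex-1-ene-1-carboxylate
Conditions: MeB(OH)2, PdCl2(dppf) (5 mol %), K3PO4, 1,4-dioxane/H2O, 80 °C
Reagents that add atoms: methylboronic acid, CB(O)O
Why: Suzuki–Miyaura coupling of the electron-poor enol triflate with methylboronic acid tolerates the free diol and fixes the methyl group and the tetrasubstituted C5=C6 double bond of the end group.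

Step 6
Reactants: 8 methyl (4S,5R)-4,5-dihydroxy-2,6,6-trimethylcyclohex-1-ene-1-carboxylate
Product: 9 methyl (4R,5R)-5-hydroxy-2,6,6-trimethyl-4-[(4-nitrobenzoyl)oxy]cyclohex-1-ene-1-carboxylate
Conditions: 4-nitrobenzoic acid, PPh3, DIAD, THF, 0 °C to rt
Reagents that add atoms: 4-nitrobenzoic acid, OC(=O)c1ccc(cc1)[N+](=O)[O-]
Why: Mitsunobu reaction, in which only the C3 oxygen of the cis-diol can be displaced (C2 is neopentylic), so the carboxylate enters at C3 with inversion and corrects the Felkin outcome of step 3 to the required (2R,3R) trans arrangement, and the nitrobenzoate should crystallise, which allows enrichment.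

Step 7
Reactants: 9 methyl (4R,5R)-5-hydroxy-2,6,6-trimethyl-4-[(4-nitrobenzoyl)oxy]cyclohex-1-ene-1-carboxylate
Product: 10 (1R,2R)-4-(hydroxymethyl)-3,3,5-trimethylcyclohex-4-ene-1,2-diol
Conditions: i-Bu2AlH (6 equiv), CH2Cl2, −78 to 0 °C; aq. potassium sodium tartrate
Reagents that add atoms: none
Why: i-Bu2AlH reduces the conjugated ester to the allylic alcohol by 1,2-addition and cleaves the nitrobenzoate in the same operation without touching the C–O bonds at the stereocentres.

Step 8
Reactants: 10 (1R,2R)-4-(hydroxymethyl)-3,3,5-trimethylcyclohex-4-ene-1,2-diol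
Product: 11 {[(4R,5R)-4,5-dihydroxy-2,6,6-trimethylcyclohex-1-en-1-yl]methyl}triphenylphosphonium bromide
Conditions: PPh3·HBr, MeOH, rt
Reagents that add atoms: triphenylphosphine hydrobromide, [Br-].c1ccc(cc1)[PH+](c1ccccc1)c1ccccc1
Why: Phosphonium salt formation by an SN1 path, in which only the primary allylic alcohol ionises under HBr to the ring-stabilised allyl cation and the phosphine captures it at the unhindered CH2 terminus while the secondary diol is inert.

Step 9
Reactants: 11 {[(4R,5R)-4,5-dihydroxy-2,6,6-trimethylcyclohex-1-en-1-yl]methyl}triphenylphosphonium bromide; 12 (2E)-4-acetoxy-2-methylbut-2-enal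
Product: 13 (2E,4E)-5-[(4R,5R)-4,5-dihydroxy-2,6,6-trimethylcyclohex-1-en-1-yl]-3-methylpenta-2,4-dien-1-yl acetate
Conditions: 1,2-epoxybutane (solvent), 65 °C; then I2 (cat.), CH2Cl2, daylight
Reagents that add atoms: none
Why: Wittig olefination of the allylic ylide, generated without strong base by the epoxide method so that the acetate survives, should form the C7=C8 bond mainly as the E isomer because of the flanking ring methyl groups, with iodine equilibrating any Z isomer and the C9=C10 geometry carried over from 12.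

Step 10
Reactants: 13 (2E,4E)-5-[(4R,5R)-4,5-dihydroxy-2,6,6-trimethylcyclohex-1-en-1-yl]-3-methylpenta-2,4-dien-1-yl acetate
Product: 14 [(2E,4E)-5-[(4R,5R)-4,5-dihydroxy-2,6,6-trimethylcyclohex-1-en-1-yl]-3-methylpenta-2,4-dien-1-yl]triphenylphosphonium bromide
Conditions: PPh3·HBr, MeOH, rt; recrystallisation
Reagents that add atoms: triphenylphosphine hydrobromide, [Br-].c1ccc(cc1)[PH+](c1ccccc1)c1ccccc1
Why: The dienylic acetate ionises under HBr to a pentadienyl cation that triphenylphosphine traps at the primary terminus, the reaction type by which polyenyl acetates are turned into Wittig salts, and the cation also lets the chain settle in the all-E form.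

Step 11
Reactants: 14 [(2E,4E)-5-[(4R,5R)-4,5-dihydroxy-2,6,6-trimethylcyclohex-1-en-1-yl]-3-methylpenta-2,4-dien-1-yl]triphenylphosphonium bromide; 15 (2E,4E,6E)-2,7-dimethylocta-2,4,6-trienedial (4 equiv)
Product: 16 (2E,4E,6E,8E,10E,12E)-13-[(4R,5R)-4,5-dihydroxy-2,6,6-trimethylcyclohex-1-en-1-yl]-2,7,11-trimethyltrideca-2,4,6,8,10,12-hexaenal
Conditions: NaOMe (1.1 equiv), MeOH/CH2Cl2, 0 °C to rt, salt added slowly to the dialdehyde; then EtOAc, reflux
Reagents that add atoms: none
Why: Wittig olefination with the symmetrical dialdehyde in excess should stop after the first condensation, the free hydroxyls are tolerated under methoxide, and heating equilibrates the new C11=C12 bond to E.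

Step 12
Reactants: 16 (2E,4E,6E,8E,10E,12E)-13-[(4R,5R)-4,5-dihydroxy-2,6,6-trimethylcyclohex-1-en-1-yl]-2,7,11-trimethyltrideca-2,4,6,8,10,12-hexaenal
Product: 17 sodium (1R,6R)-6-hydroxy-3,5,5-trimethyl-4-[(1E,3E,5E,7E,9E,11E)-3,7,12-trimethyl-13-oxotrideca-1,3,5,7,9,11-hexaen-1-yl]cyclohex-3-en-1-yl sulfate
Conditions: SO3·pyridine (1.3 equiv), pyridine/DMF, 0 °C to rt; aq. NaHCO3
Reagents that add atoms: sulfur trioxide–pyridine complex, [O-]S(=O)(=O)[n+]1ccccc1; sodium hydrogencarbonate, [Na+].OC([O-])=O
Why: O-Sulfation with the sulfur trioxide–pyridine complex should take the secondary C3 hydroxyl because the C2 hydroxyl is shielded by the adjacent gem-dimethyl carbon, and the configuration is retained since no C–O bond is broken.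

Step 13
Reactants: 17 sodium (1R,6R)-6-hydroxy-3,5,5-trimethyl-4-[(1E,3E,5E,7E,9E,11E)-3,7,12-trimethyl-13-oxotrideca-1,3,5,7,9,11-hexaen-1-yl]cyclohex-3-en-1-yl sulfate; 14 [(2E,4E)-5-[(4R,5R)-4,5-dihydroxy-2,6,6-trimethylcyclohex-1-en-1-yl]-3-methylpenta-2,4-dien-1-yl]triphenylphosphonium bromide
Product: 19 (2R,3R,2′R,3′R)-all-E-β,β-carotene-2,3,2′,3′-tetrol 3-(hydrogen sulfate), via sodium salt of the target 18 (not isolated)
Conditions: NaOMe (1.2 equiv), MeOH/CH2Cl2, 0 °C to rt; EtOH, 60 °C, dark; then HCl (1.0 equiv, 0.1 M aq.), 0 °C, extraction into n-BuOH/EtOAc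
Reagents that add atoms: none
Why: The second Wittig olefination joins the unsulfated C15 unit to the sulfated C25 aldehyde (the sulfate monoester anion and the free hydroxyls are inert to methoxide), heating should give the all-E polyene, and one equivalent of acid turns the sodium salt 18 into the hydrogen sulfate.

**Compound list**

1 | 3-methylbut-2-en-1-ol (prenol) | CC(C)=CCO | starting material
2 | [(2S)-3,3-dimethyloxiran-2-yl]methanol | OC[C@H]1C(C)(C)O1 | intermediate
3 | (2R)-3,3-dimethyloxirane-2-carbaldehyde | O=C[C@H]1C(C)(C)O1 | intermediate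
4 | 1-methoxy-1,3-bis(trimethylsilyloxy)buta-1,3-diene (bis-silyl dienol ether of methyl acetoacetate, E/Z mixture as supplied) | COC(O[Si](C)(C)C)=CC(=C)O[Si](C)(C)C | starting material
5 | methyl (5S)-5-[(2S)-3,3-dimethyloxiran-2-yl]-3,5-bis(trimethylsilyloxy)pent-2-enoate (enol ether geometry not defined) | COC(=O)C=C(O[Si](C)(C)C)C[C@H](O[Si](C)(C)C)[C@H]1C(C)(C)O1 | intermediate (not isolated)
6 | methyl (4S,5R)-4,5-dihydroxy-6,6-dimethyl-2-oxocyclohexane-1-carboxylate (cis-diol; keto/enol mixture, C1 of the ring epimerisable) | COC(=O)C1C(=O)C[C@H](O)[C@H](O)C1(C)C | intermediate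
7 | methyl (4S,5R)-4,5-dihydroxy-6,6-dimethyl-2-{[(trifluoromethyl)sulfonyl]oxy}cyclohex-1-ene-1-carboxylate | COC(=O)C1=C(OS(=O)(=O)C(F)(F)F)C[C@H](O)[C@H](O)C1(C)C | intermediate
8 | methyl (4S,5R)-4,5-dihydroxy-2,6,6-trimethylcyclohex-1-ene-1-carboxylate | COC(=O)C1=C(C)C[C@H](O)[C@H](O)C1(C)C | intermediate
9 | methyl (4R,5R)-5-hydroxy-2,6,6-trimethyl-4-[(4-nitrobenzoyl)oxy]cyclohex-1-ene-1-carboxylate | COC(=O)C1=C(C)C[C@@H](OC(=O)c2ccc(cc2)[N+](=O)[O-])[C@H](O)C1(C)C | intermediate
10 | (1R,2R)-4-(hydroxymethyl)-3,3,5-trimethylcyclohex-4-ene-1,2-diol | CC1=C(CO)C(C)(C)[C@@H](O)[C@H](O)C1 | intermediate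
11 | {[(4R,5R)-4,5-dihydroxy-2,6,6-trimethylcyclohex-1-en-1-yl]methyl}triphenylphosphonium bromide | CC1=C(C[P+](c2ccccc2)(c2ccccc2)c2ccccc2)C(C)(C)[C@@H](O)[C@H](O)C1.[Br-] | intermediate
12 | (2E)-4-acetoxy-2-methylbut-2-enal | CC(=O)OC/C=C(C)/C=O | starting material
13 | (2E,4E)-5-[(4R,5R)-4,5-dihydroxy-2,6,6-trimethylcyclohex-1-en-1-yl]-3-methylpenta-2,4-dien-1-yl acetate | CC1=C(/C=C/C(C)=C/COC(C)=O)C(C)(C)[C@@H](O)[C@H](O)C1 | intermediate
14 | [(2E,4E)-5-[(4R,5R)-4,5-dihydroxy-2,6,6-trimethylcyclohex-1-en-1-yl]-3-methylpenta-2,4-dien-1-yl]triphenylphosphonium bromide | CC1=C(/C=C/C(C)=C/C[P+](c2ccccc2)(c2ccccc2)c2ccccc2)C(C)(C)[C@@H](O)[C@H](O)C1.[Br-] | intermediate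
15 | (2E,4E,6E)-2,7-dimethylocta-2,4,6-trienedial | O=C/C(C)=C/C=C/C=C(C)/C=O | starting material
16 | (2E,4E,6E,8E,10E,12E)-13-[(4R,5R)-4,5-dihydroxy-2,6,6-trimethylcyclohex-1-en-1-yl]-2,7,11-trimethyltrideca-2,4,6,8,10,12-hexaenal | CC1=C(/C=C/C(C)=C/C=C/C(C)=C/C=C/C=C(C)/C=O)C(C)(C)[C@@H](O)[C@H](O)C1 | intermediate
17 | sodium (1R,6R)-6-hydroxy-3,5,5-trimethyl-4-[(1E,3E,5E,7E,9E,11E)-3,7,12-trimethyl-13-oxotrideca-1,3,5,7,9,11-hexaen-1-yl]cyclohex-3-en-1-yl sulfate | CC1=C(/C=C/C(C)=C/C=C/C(C)=C/C=C/C=C(C)/C=O)C(C)(C)[C@@H](O)[C@H](OS(=O)(=O)[O-])C1.[Na+] | intermediate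
18 | sodium salt of the target (sodium 3-sulfate of (2R,3R,2′R,3′R)-all-E-β,β-carotene-2,3,2′,3′-tetrol) | CC1=C(/C=C/C(C)=C/C=C/C(C)=C/C=C/C=C(C)/C=C/C=C(C)/C=C/C2=C(C)C[C@@H](OS(=O)(=O)[O-])[C@H](O)C2(C)C)C(C)(C)[C@@H](O)[C@H](O)C1.[Na+] | intermediate (not isolated)
19 | (2R,3R,2′R,3′R)-all-E-β,β-carotene-2,3,2′,3′-tetrol 3-(hydrogen sulfate) | CC1=C(/C=C/C(C)=C/C=C/C(C)=C/C=C/C=C(C)/C=C/C=C(C)/C=C/C2=C(C)C[C@@H](OS(=O)(=O)O)[C@H](O)C2(C)C)C(C)(C)[C@@H](O)[C@H](O)C1 | target

**Step count and risks**

Total step count: 13. Longest linear sequence: 13 steps (1 to 19; salt 14 is made once and used in steps 11 and 13).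

Steps most likely to fail:

1. Step 3 (proposed new method). What may go wrong: Lewis-acid-induced rearrangement of the epoxide by hydride shift, or loss of the enol silane before the epoxide opens, so that the second bond does not form or forms through oxygen. The fallback makes the two bonds in separate operations of known type and sets out from 3. Aldol addition of the dianion of methyl acetoacetate (NaH, then n-BuLi, THF, −78 °C), under which the epoxide is inert, should give methyl (5S)-5-[(2S)-3,3-dimethyloxiran-2-yl]-5-hydroxy-3-oxopentanoate F1. Silylation of the hydroxyl and of the enol (TBSOTf, Et3N, CH2Cl2, −78 to 0 °C) should give methyl (5S)-3,5-bis[(tert-butyldimethylsilyl)oxy]-5-[(2S)-3,3-dimethyloxiran-2-yl]pent-2-enoate F2. A separate epoxide-initiated cyclization terminated by the enol silane (MeAlCl2, CH2Cl2, −78 °C), the known closing event of epoxy-polyene cyclizations, should give methyl (4S,5R)-4-[(tert-butyldimethylsilyl)oxy]-5-hydroxy-6,6-dimethyl-2-oxocyclohexane-1-carboxylate F3. HF·pyridine in THF removes the silyl ether and the route is rejoined at 6.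

2. Step 6. What may go wrong: elimination toward the conjugated diene ester, or formation of an unreactive cyclic dioxyphosphorane from the cis-diol, instead of substitution with inversion. The fallback replaces the redox condensation by a sulfonate displacement and sets out from 8. Selective sulfonylation of the less hindered C3 hydroxyl (ClCH2SO2Cl, pyridine, CH2Cl2, 0 °C) should give methyl (4S,5R)-4-{[(chloromethyl)sulfonyl]oxy}-5-hydroxy-2,6,6-trimethylcyclohex-1-ene-1-carboxylate F4. Displacement with CsOAc and 18-crown-6 (toluene, 80 °C) with inversion should give methyl (4R,5R)-4-acetoxy-5-hydroxy-2,6,6-trimethylcyclohex-1-ene-1-carboxylate F5. Reduction of both esters with i-Bu2AlH as in step 7 rejoins the route at 10.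

3. Step 9. What may go wrong: slow olefination by the hindered ring-substituted ylide and incomplete control of the geometry of the new double bond. The fallback reverses the polarity of the coupling and sets out from 10. Oxidation of the allylic alcohol (MnO2, CH2Cl2) should give (4R,5R)-4,5-dihydroxy-2,6,6-trimethylcyclohex-1-ene-1-carbaldehyde F6. Horner–Wadsworth–Emmons reaction with triethyl 3-methyl-4-phosphonobut-2-enoate (LiN(SiMe3)2 in excess, THF, −78 °C to rt) should give ethyl (2E,4E)-5-[(4R,5R)-4,5-dihydroxy-2,6,6-trimethylcyclohex-1-en-1-yl]-3-methylpenta-2,4-dienoate F7. Reduction with i-Bu2AlH should give (2E,4E)-5-[(4R,5R)-4,5-dihydroxy-2,6,6-trimethylcyclohex-1-en-1-yl]-3-methylpenta-2,4-dien-1-ol F8. PPh3·HBr in MeOH then rejoins the route at 14.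

Further compounds
F1 | step 3 | methyl (5S)-5-[(2S)-3,3-dimethyloxiran-2-yl]-5-hydroxy-3-oxopentanoate | COC(=O)CC(=O)C[C@H](O)[C@H]1C(C)(C)O1
F2 | step 3 | methyl (5S)-3,5-bis[(tert-butyldimethylsilyl)oxy]-5-[(2S)-3,3-dimethyloxiran-2-yl]pent-2-enoate (enol ether geometry not defined) | COC(=O)C=C(O[Si](C)(C)C(C)(C)C)C[C@H](O[Si](C)(C)C(C)(C)C)[C@H]1C(C)(C)O1
F3 | step 3 | methyl (4S,5R)-4-[(tert-butyldimethylsilyl)oxy]-5-hydroxy-6,6-dimethyl-2-oxocyclohexane-1-carboxylate | COC(=O)C1C(=O)C[C@H](O[Si](C)(C)C(C)(C)C)[C@H](O)C1(C)C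
F4 | step 6 | methyl (4S,5R)-4-{[(chloromethyl)sulfonyl]oxy}-5-hydroxy-2,6,6-trimethylcyclohex-1-ene-1-carboxylate | COC(=O)C1=C(C)C[C@H](OS(=O)(=O)CCl)[C@H](O)C1(C)C
F5 | step 6 | methyl (4R,5R)-4-acetoxy-5-hydroxy-2,6,6-trimethylcyclohex-1-ene-1-carboxylate | COC(=O)C1=C(C)C[C@@H](OC(C)=O)[C@H](O)C1(C)C
F6 | step 9 | (4R,5R)-4,5-dihydroxy-2,6,6-trimethylcyclohex-1-ene-1-carbaldehyde | CC1=C(C=O)C(C)(C)[C@@H](O)[C@H](O)C1
F7 | step 9 | ethyl (2E,4E)-5-[(4R,5R)-4,5-dihydroxy-2,6,6-trimethylcyclohex-1-en-1-yl]-3-methylpenta-2,4-dienoate | CC1=C(/C=C/C(C)=C/C(=O)OCC)C(C)(C)[C@@H](O)[C@H](O)C1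
F8 | step 9 | (2E,4E)-5-[(4R,5R)-4,5-dihydroxy-2,6,6-trimethylcyclohex-1-en-1-yl]-3-methylpenta-2,4-dien-1-ol | CC1=C(/C=C/C(C)=C/CO)C(C)(C)[C@@H](O)[C@H](O)C1
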